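Ring A (isochromanone numbering; C9 is the CH2 on C3) carries two meta oxygens that already differ, C8–OH and C6–OCH3. C7–H lies between them, and C5–CH3 and the C4a alkyl branch follow. This 1-hydroxy-3-alkoxy-4,5-dialkyl pattern is what a 2,3-dialkylcyclobutenone and an alkoxyacetylene give on heating.
Ring B (the lactol) opens to the C3 keto acid. C1 is carried as a vinyl group on C8a until C3 is a ketone, because a free C3 hydroxyl would attack a C1 ester. The C9 ester comes from 2,4-bis(benzyloxy)-5,6-dimethylbenzoic acid 29.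
Key disconnection: ring A from cyclobutenone 12 and methoxyacetylene 15, forming bonds C7–C8, C5–C6 and C8–C8a.
Cyclobutenone 12 comes from internal alkyne 8 and dichloroketene. The C4 stereocentre comes from (R)-but-3-yn-2-ol by Marshall propargylation.
Ring order: the sacrificial four-membered ring (step 5), ring A (step 8), ring B (step 19). The aryl ring of the ester is bought as 4,5-dimethylresorcinol.

Key step: step 8

Assumption: C3 is a hemiketal carbon that equilibrates through the open keto acid. The (3R) form, with the hydroxyl axial and trans to the pseudo-axial C4 methyl, is taken to be the preferred anomer, so only C4 has to be set by synthesis.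
Notation: TBS = tert-butyldimethylsilyl, Bn = benzyl.

Step 1
Reactants: 1 (R)-but-3-yn-2-ol
Product: 2 (R)-but-3-yn-2-yl methanesulfonate
Conditions: MsCl, Et3N, CH2Cl2, −78 → 0 °C
Reagents that add atoms: methanesulfonyl chloride, CS(=O)(=O)Cl
Why: Sulfonylation of the alcohol oxygen (mesylate formation) leaves the C–O bond intact, so the R configuration is kept and the leaving group for the palladium step is in place.

Step 2
Reactants: 2 (R)-but-3-yn-2-yl methanesulfonate; 3 (tert-butyldimethylsilyloxy)acetaldehyde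
Product: 5 (2S,3S)-1-(tert-butyldimethylsilyloxy)-3-methylpent-4-yn-2-ol, via allenylzinc mesylate 4 (not isolated)
Conditions: Pd(OAc)2 (5 mol %), PPh3 (5 mol %), Et2Zn (3 equiv), THF, −78 → −20 °C; then cold 1 M HCl
Reagents that add atoms: none
Why: Marshall propargylation: zerovalent palladium formed in the flask displaces the mesylate in an anti SN2′ sense, Et2Zn converts the allenylpalladium into (P)-allenylzinc 4, and 4 adds to the aldehyde through a cyclic SE2′ transition state, so the methyl-bearing carbon (the future C4) is set as S by chirality transfer with net inversion and the carbinol comes out anti; that carbinol centre is erased in step 17, so only the chirality transfer matters.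

Step 3
Reactants: 5 (2S,3S)-1-(tert-butyldimethylsilyloxy)-3-methylpent-4-yn-2-ol
Product: 6 (3S,4S)-4,5-bis(tert-butyldimethylsilyloxy)-3-methylpent-1-yne
Conditions: TBSOTf, 2,6-lutidine, CH2Cl2, 0 °C
Reagents that add atoms: tert-butyldimethylsilyl triflate, CC(C)(C)[Si](C)(C)OS(=O)(=O)C(F)(F)F
Why: Silyl ether formation with the reactive triflate covers the hindered secondary alcohol under conditions that touch neither the alkyne nor the two stereocentres.

Step 4
Reactants: 6 (3S,4S)-4,5-bis(tert-butyldimethylsilyloxy)-3-methylpent-1-yne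
Product: 8 (4S,5S)-5,6-bis(tert-butyldimethylsilyloxy)-4-methylhex-2-yne, via lithium acetylide 7 (not isolated)
Conditions: n-BuLi (1.05 equiv), THF, −78 °C; MeI, −78 °C → rt
Reagents that add atoms: iodomethane, CI
Why: Deprotonation of the terminal alkyne and SN2 alkylation of the acetylide bring in the carbon that becomes the C5 methyl group, and the far less acidic propargylic C–H is not touched.

Step 5
Reactants: 8 (4S,5S)-5,6-bis(tert-butyldimethylsilyloxy)-4-methylhex-2-yne; 9 trichloroacetyl chloride
Product: 11 4,4-dichloro-2-methyl-3-[(2S,3S)-3,4-bis(tert-butyldimethylsilyloxy)butan-2-yl]cyclobut-2-en-1-one, via dichloroketene 10 (not isolated)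
Conditions: Zn(Cu), Et2O–DME, rt
Reagents that add atoms: none
Why: Ketene–alkyne (2+2) cycloaddition with dichloroketene made by zinc dechlorination of 9: the ketene carbonyl carbon should bond to the less hindered, methyl-bearing alkyne carbon while positive charge builds on the carbon bearing the branched chain, which puts CH3 on C2 and the chain on C3 of the ring; DME ties up ZnCl2 so that the silyl ethers survive, and any regioisomer is removed by chromatography here or after step 6.

Step 6
Reactants: 11 4,4-dichloro-2-methyl-3-[(2S,3S)-3,4-bis(tert-butyldimethylsilyloxy)butan-2-yl]cyclobut-2-en-1-one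
Product: 12 2-methyl-3-[(2S,3S)-3,4-bis(tert-butyldimethylsilyloxy)butan-2-yl]cyclobut-2-en-1-one
Conditions: Zn dust, AcOH, TMEDA, EtOH, 0 °C → rt
Reagents that add atoms: none
Why: Reductive dechlorination of the α,α-dichloroketone by zinc in buffered acetic acid replaces both chlorines by hydrogen, and the mild medium leaves the strained enone, the silyl ethers and the chain stereocentres alone.

Step 7
Reactants: 13 chloroacetaldehyde dimethyl acetal
Product: 15 methoxyacetylene, via sodium methoxyacetylide 14 (not isolated)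
Conditions: NaNH2 (3 equiv), liquid NH3, −33 °C; then cold saturated aq NaCl, distillation into a cold trap
Reagents that add atoms: none
Why: Twofold base-induced elimination: sodium amide removes HCl and then methanol from the chloroacetal and holds the product as its acetylide until the cold aqueous quench, after which the low-boiling ynol ether is distilled and used at once.

Step 8
Reactants: 12 2-methyl-3-[(2S,3S)-3,4-bis(tert-butyldimethylsilyloxy)butan-2-yl]cyclobut-2-en-1-one; 15 methoxyacetylene
Product: 20 3-methoxy-4-methyl-5-[(2S,3S)-3,4-bis(tert-butyldimethylsilyloxy)butan-2-yl]phenol, via vinylketene 16 (not isolated), via vinylcyclobutenone 17 (not isolated), via dienylketene 18 (not isolated), via cyclohexadienone 19 (not isolated)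
Conditions: 15 (3 equiv), toluene, sealed tube, 80 °C, then 110 °C
Reagents that add atoms: none
Why: This is a Danheiser benzannulation, a known reaction of cyclobutenones with alkoxyacetylenes: heat opens 12 by four-electron electrocyclic cleavage of its C(=O)–CH2 bond to vinylketene 16, whose ketene unit adds 15 in a (2+2) cycloaddition (new bonds C7–C8 and C5–C6) to give 17. Cyclobutenone 17 opens reversibly to dienylketene 18, and the isomer with the alkenyl arm cis to the ketene arm closes ring A, a six-membered carbocycle, by six-electron electrocyclisation (bond C8–C8a), after which dienone 19 tautomerises to phenol 20. The selectivity needed is the orientation of the ynol ether, and its polarisation secures it: the nucleophilic unsubstituted carbon attacks the electrophilic ketene carbonyl carbon, so OCH3 ends on C6, H on C7 and the ketene oxygen becomes the free C8 phenol, which gives the two meta oxygens already differentiated. The methyl on C2 and the chain on C3 of 12 stay bonded to neighbouring carbons throughout and therefore map onto C5 and C4a. No lasting stereocentre is made (the quaternary carbon of 17 is erased on ring opening), and the C4 centre, which is only vinylogously acidic in 12, meets neither acid nor base and is carried through unchanged together with both silyl ethers.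

Step 9
Reactants: 20 3-methoxy-4-methyl-5-[(2S,3S)-3,4-bis(tert-butyldimethylsilyloxy)butan-2-yl]phenol
Product: 21 1-(benzyloxy)-3-methoxy-4-methyl-5-[(2S,3S)-3,4-bis(tert-butyldimethylsilyloxy)butan-2-yl]benzene
Conditions: BnBr, K2CO3, DMF, rt
Reagents that add atoms: benzyl bromide, BrCc1ccccc1
Why: Williamson ether synthesis on the unhindered phenoxide protects C8–OH as a benzyl ether that survives bromination, cross-coupling, fluoride and the oxidations and is removed in the last step.

Step 10
Reactants: 21 1-(benzyloxy)-3-methoxy-4-methyl-5-[(2S,3S)-3,4-bis(tert-butyldimethylsilyloxy)butan-2-yl]benzene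
Product: 22 1-(benzyloxy)-2-bromo-5-methoxy-4-methyl-3-[(2S,3S)-3,4-bis(tert-butyldimethylsilyloxy)butan-2-yl]benzene (bromine on C8a)
Conditions: NBS (1.0 equiv), MeCN, −20 → 0 °C, dark
Reagents that add atoms: N-bromosuccinimide, O=C1CCC(=O)N1Br
Why: Electrophilic aromatic bromination: C8a is para to the C6 methoxyl and ortho to the C8 benzyloxy group, whereas C7 lies between two alkoxy groups and is shielded by the methoxyl methyl, which the C5 methyl forces to point toward C7, so bromine should enter at C8a.

Step 11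
Reactants: 22 1-(benzyloxy)-2-bromo-5-methoxy-4-methyl-3-[(2S,3S)-3,4-bis(tert-butyldimethylsilyloxy)butan-2-yl]benzene
Product: 23 1-(benzyloxy)-2-ethenyl-5-methoxy-4-methyl-3-[(2S,3S)-3,4-bis(tert-butyldimethylsilyloxy)butan-2-yl]benzene
Conditions: vinylboronic acid pinacol ester, Pd(OAc)2 (5 mol %), SPhos (10 mol %), K3PO4, toluene–H2O, 90 °C
Reagents that add atoms: vinylboronic acid pinacol ester, C=CB1OC(C)(C)C(C)(C)O1
Why: Suzuki–Miyaura coupling with a bulky electron-rich biarylphosphine tolerates the two ortho substituents and installs C1 as a vinyl group, a carboxyl surrogate that a free C3 hydroxyl cannot attack, whereas a C1 ester would lactonise as soon as that hydroxyl is released.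

Step 12
Reactants: 23 1-(benzyloxy)-2-ethenyl-5-methoxy-4-methyl-3-[(2S,3S)-3,4-bis(tert-butyldimethylsilyloxy)butan-2-yl]benzene
Product: 24 (2S,3S)-3-[3-(benzyloxy)-2-ethenyl-5-methoxy-6-methylphenyl]butane-1,2-diol
Conditions: Bu4NF, THF, 0 °C → rt
Reagents that add atoms: none
Why: Fluoride-induced cleavage of both silyl ethers gives the diol, and nothing in the molecule is electrophilic enough to be attacked by the alkoxides that form.

Step 13
Reactants: 25 4,5-dimethylresorcinol
Product: 27 2,4-dihydroxy-5,6-dimethylbenzaldehyde, via aryl iminium chloride 26 (not isolated)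
Conditions: POCl3, DMF, MeCN, 0 °C → rt; then H2O, 50 °C
Reagents that add atoms: N,N-dimethylformamide, CN(C)C=O; water, O
Why: Vilsmeier–Haack formylation goes to the ring position that is para to one hydroxyl and ortho to the other rather than to the crowded position between the two hydroxyls, which gives the 2,4-dihydroxy-5,6-dimethyl pattern.

Step 14
Reactants: 27 2,4-dihydroxy-5,6-dimethylbenzaldehyde
Product: 28 2,4-bis(benzyloxy)-5,6-dimethylbenzaldehyde
Conditions: BnBr (2.5 equiv), K2CO3, DMF, 60 °C
Reagents that add atoms: benzyl bromide, BrCc1ccccc1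
Why: Twofold Williamson ether synthesis, with gentle heating so that the hydrogen-bonded ortho hydroxyl is alkylated as well.

Step 15
Reactants: 28 2,4-bis(benzyloxy)-5,6-dimethylbenzaldehyde
Product: 29 2,4-bis(benzyloxy)-5,6-dimethylbenzoic acid
Conditions: NaClO2, NaH2PO4, 2-methyl-2-butene, t-BuOH–H2O, rt
Reagents that add atoms: sodium chlorite, [Na+].[O-]Cl=O
Why: Pinnick oxidation converts the hindered electron-rich aldehyde into the acid, and the alkene scavenger takes up hypochlorous acid before it can chlorinate the ring.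

Step 16
Reactants: 24 (2S,3S)-3-[3-(benzyloxy)-2-ethenyl-5-methoxy-6-methylphenyl]butane-1,2-diol; 29 2,4-bis(benzyloxy)-5,6-dimethylbenzoic acid
Product: 31 (2S,3S)-3-[3-(benzyloxy)-2-ethenyl-5-methoxy-6-methylphenyl]-2-hydroxybutyl 2,4-bis(benzyloxy)-5,6-dimethylbenzoate, via acid chloride 30 (not isolated)
Conditions: 29, (COCl)2, DMF (cat.), CH2Cl2, 0 °C → rt, concentrate; then 24, Et3N, DMAP (cat.), CH2Cl2, −20 → 0 °C
Reagents that add atoms: none
Why: Nucleophilic acyl substitution through the acid chloride with DMAP catalysis: the doubly ortho-substituted aroyl chloride should discriminate strongly between the primary C9 hydroxyl and the secondary C3 hydroxyl, which is flanked by the aryl-bearing methine.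

Step 17
Reactants: 31 (2S,3S)-3-[3-(benzyloxy)-2-ethenyl-5-methoxy-6-methylphenyl]-2-hydroxybutyl 2,4-bis(benzyloxy)-5,6-dimethylbenzoate
Product: 32 (3S)-3-[3-(benzyloxy)-2-ethenyl-5-methoxy-6-methylphenyl]-2-oxobutyl 2,4-bis(benzyloxy)-5,6-dimethylbenzoate
Conditions: Dess–Martin periodinane, CH2Cl2, 0 °C → rt
Reagents that add atoms: none
Why: Dess–Martin oxidation turns the C3 carbinol into the ketone under nearly neutral conditions, so the C4 centre, whose enolisation is disfavoured by the twisted, doubly ortho-substituted aryl group, should not epimerise.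

Step 18
Reactants: 32 (3S)-3-[3-(benzyloxy)-2-ethenyl-5-methoxy-6-methylphenyl]-2-oxobutyl 2,4-bis(benzyloxy)-5,6-dimethylbenzoate
Product: 33 (3S)-3-[3-(benzyloxy)-2-formyl-5-methoxy-6-methylphenyl]-2-oxobutyl 2,4-bis(benzyloxy)-5,6-dimethylbenzoate
Conditions: OsO4 (cat.), NaIO4, 2,6-lutidine, dioxane–H2O, rt
Reagents that add atoms: sodium periodate (oxygen passed on through OsO4), [Na+].[O-]I(=O)(=O)=O
Why: Lemieux–Johnson cleavage: catalytic osmylation of the only alkene and periodate cleavage of the resulting diol give the C1 aldehyde, and 2,6-lutidine is too weak a base to enolise the ketone.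

Step 19
Reactants: 33 (3S)-3-[3-(benzyloxy)-2-formyl-5-methoxy-6-methylphenyl]-2-oxobutyl 2,4-bis(benzyloxy)-5,6-dimethylbenzoate
Product: 35 [(3R,4S)-8-(benzyloxy)-3-hydroxy-6-methoxy-4,5-dimethyl-1-oxo-3,4-dihydro-1H-isochromen-3-yl]methyl 2,4-bis(benzyloxy)-5,6-dimethylbenzoate, via keto acid 34 (not isolated)
Conditions: NaClO2, NaH2PO4, 2-methyl-2-butene, t-BuOH–H2O, 0 °C → rt
Reagents that add atoms: sodium chlorite, [Na+].[O-]Cl=O
Why: Pinnick oxidation gives keto acid 34, which closes ring B by 6-exo-trig addition of the carboxyl oxygen to the C3 ketone; C3 is set under thermodynamic control by ring–chain equilibration, with the hydroxyl axial (anomeric effect) and trans to the C4 methyl, which sits pseudo-axial to avoid the C5 methyl.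

Step 20
Reactants: 35 [(3R,4S)-8-(benzyloxy)-3-hydroxy-6-methoxy-4,5-dimethyl-1-oxo-3,4-dihydro-1H-isochromen-3-yl]methyl 2,4-bis(benzyloxy)-5,6-dimethylbenzoate
Product: 36 [(3R,4S)-3,8-dihydroxy-6-methoxy-4,5-dimethyl-1-oxo-3,4-dihydro-1H-isochromen-3-yl]methyl 2,4-dihydroxy-5,6-dimethylbenzoate (CNP0072952.2)
Conditions: H2 (1 atm), Pd/C (10 wt %), EtOAc, rt
Reagents that add atoms: none
Why: Catalytic hydrogenolysis removes the three benzyl ethers under neutral conditions that touch neither the lactol, the C9 ester nor C4, and the lactol stays at its equilibrium configuration.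

Compound list
1 | (R)-but-3-yn-2-ol | C#C[C@@H](C)O | starting material
2 | (R)-but-3-yn-2-yl methanesulfonate | C#C[C@@H](C)OS(C)(=O)=O | intermediate
3 | (tert-butyldimethylsilyloxy)acetaldehyde | O=CCO[Si](C)(C)C(C)(C)C | starting material
4 | (P)-buta-1,2-dien-1-ylzinc methanesulfonate | CS(=O)(=O)O[Zn]C([H])=[C@@]=C([H])C | intermediate
5 | (2S,3S)-1-(tert-butyldimethylsilyloxy)-3-methylpent-4-yn-2-ol | C#C[C@H](C)[C@H](O)CO[Si](C)(C)C(C)(C)C | intermediate
6 | (3S,4S)-4,5-bis(tert-butyldimethylsilyloxy)-3-methylpent-1-yne | C#C[C@H](C)[C@H](O[Si](C)(C)C(C)(C)C)CO[Si](C)(C)C(C)(C)C | intermediate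
7 | lithium acetylide of 6 | [Li]C#C[C@H](C)[C@H](O[Si](C)(C)C(C)(C)C)CO[Si](C)(C)C(C)(C)C | intermediate
8 | (4S,5S)-5,6-bis(tert-butyldimethylsilyloxy)-4-methylhex-2-yne | CC#C[C@H](C)[C@H](O[Si](C)(C)C(C)(C)C)CO[Si](C)(C)C(C)(C)C | intermediate
9 | trichloroacetyl chloride | O=C(Cl)C(Cl)(Cl)Cl | starting material
10 | dichloroketene | O=C=C(Cl)Cl | intermediate
11 | 4,4-dichloro-2-methyl-3-[(2S,3S)-3,4-bis(tert-butyldimethylsilyloxy)butan-2-yl]cyclobut-2-en-1-one | CC1=C(C(Cl)(Cl)C1=O)[C@H](C)[C@H](O[Si](C)(C)C(C)(C)C)CO[Si](C)(C)C(C)(C)C | intermediate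
12 | 2-methyl-3-[(2S,3S)-3,4-bis(tert-butyldimethylsilyloxy)butan-2-yl]cyclobut-2-en-1-one | CC1=C(CC1=O)[C@H](C)[C@H](O[Si](C)(C)C(C)(C)C)CO[Si](C)(C)C(C)(C)C | intermediate
13 | chloroacetaldehyde dimethyl acetal | COC(CCl)OC | starting material
14 | sodium methoxyacetylide | [Na+].[C-]#COC | intermediate
15 | methoxyacetylene | COC#C | intermediate
16 | vinylketene from ring opening of 12 | O=C=C(C)C(=C)[C@H](C)[C@H](O[Si](C)(C)C(C)(C)C)CO[Si](C)(C)C(C)(C)C | intermediate
17 | 3-methoxy-4-methyl-4-alkenylcyclobut-2-en-1-one (both epimers at the ring quaternary carbon) | COC1=CC(=O)C1(C)C(=C)[C@H](C)[C@H](O[Si](C)(C)C(C)(C)C)CO[Si](C)(C)C(C)(C)C | intermediate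
18 | dienylketene with the alkenyl arm cis to the ketene arm | O=C=C/C(OC)=C(/C)C(=C)[C@H](C)[C@H](O[Si](C)(C)C(C)(C)C)CO[Si](C)(C)C(C)(C)C | intermediate
19 | 3-methoxy-4-methyl-5-alkylcyclohexa-2,4-dien-1-one | COC1=CC(=O)CC(=C1C)[C@H](C)[C@H](O[Si](C)(C)C(C)(C)C)CO[Si](C)(C)C(C)(C)C | intermediate
20 | 3-methoxy-4-methyl-5-[(2S,3S)-3,4-bis(tert-butyldimethylsilyloxy)butan-2-yl]phenol | COc1cc(O)cc(c1C)[C@H](C)[C@H](O[Si](C)(C)C(C)(C)C)CO[Si](C)(C)C(C)(C)C | intermediate
21 | benzyl ether of 20 | COc1cc(OCc2ccccc2)cc(c1C)[C@H](C)[C@H](O[Si](C)(C)C(C)(C)C)CO[Si](C)(C)C(C)(C)C | intermediate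
22 | C8a bromide of 21 | COc1cc(OCc2ccccc2)c(Br)c(c1C)[C@H](C)[C@H](O[Si](C)(C)C(C)(C)C)CO[Si](C)(C)C(C)(C)C | intermediate
23 | C8a vinyl arene | COc1cc(OCc2ccccc2)c(C=C)c(c1C)[C@H](C)[C@H](O[Si](C)(C)C(C)(C)C)CO[Si](C)(C)C(C)(C)C | intermediate
24 | (2S,3S)-3-[3-(benzyloxy)-2-ethenyl-5-methoxy-6-methylphenyl]butane-1,2-diol | COc1cc(OCc2ccccc2)c(C=C)c(c1C)[C@H](C)[C@H](O)CO | intermediate
25 | 4,5-dimethylresorcinol | Cc1cc(O)cc(O)c1C | starting material
26 | (2,4-dihydroxy-5,6-dimethylbenzylidene)dimethyliminium chloride | C[N+](C)=Cc1c(O)cc(O)c(C)c1C.[Cl-] | intermediate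
27 | 2,4-dihydroxy-5,6-dimethylbenzaldehyde | O=Cc1c(O)cc(O)c(C)c1C | intermediate
28 | 2,4-bis(benzyloxy)-5,6-dimethylbenzaldehyde | O=Cc1c(OCc2ccccc2)cc(OCc2ccccc2)c(C)c1C | intermediate
29 | 2,4-bis(benzyloxy)-5,6-dimethylbenzoic acid | O=C(O)c1c(OCc2ccccc2)cc(OCc2ccccc2)c(C)c1C | intermediate
30 | 2,4-bis(benzyloxy)-5,6-dimethylbenzoyl chloride | O=C(Cl)c1c(OCc2ccccc2)cc(OCc2ccccc2)c(C)c1C | intermediate
31 | C9 ester with free C3 hydroxyl | COc1cc(OCc2ccccc2)c(C=C)c(c1C)[C@H](C)[C@H](O)COC(=O)c1c(OCc2ccccc2)cc(OCc2ccccc2)c(C)c1C | intermediate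
32 | C3 ketone with C8a vinyl group | COc1cc(OCc2ccccc2)c(C=C)c(c1C)[C@H](C)C(=O)COC(=O)c1c(OCc2ccccc2)cc(OCc2ccccc2)c(C)c1C | intermediate
33 | C3 ketone with C1 aldehyde | COc1cc(OCc2ccccc2)c(C=O)c(c1C)[C@H](C)C(=O)COC(=O)c1c(OCc2ccccc2)cc(OCc2ccccc2)c(C)c1C | intermediate
34 | open keto acid | COc1cc(OCc2ccccc2)c(C(=O)O)c(c1C)[C@H](C)C(=O)COC(=O)c1c(OCc2ccccc2)cc(OCc2ccccc2)c(C)c1C | intermediate
35 | tribenzyl-protected (3R,4S)-lactol | COc1cc(OCc3ccccc3)c2c(c1C)[C@H](C)[C@](O)(COC(=O)c1c(OCc3ccccc3)cc(OCc3ccccc3)c(C)c1C)OC2=O | intermediate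
36 | CNP0072952.2, (3R,4S) | COc1cc(O)c2c(c1C)[C@H](C)[C@](O)(COC(=O)c1c(O)cc(O)c(C)c1C)OC2=O | target

Total steps: 20. Longest linear sequence: 16 steps (steps 1–6, 8–12 and 16–20).

Steps most likely to fail

**Step 8 (key step).**
- What may go wrong: the ynol ether may oligomerise or escape into the head space before the tetrasubstituted cyclobutenone has opened. The vinylketene may also be intercepted by phenol already formed (O-acylation), which drains both partners.
- Fallback: make the same vinylketene 16 at room temperature by photochemical Wolff rearrangement instead of thermal ring opening.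
- It sets out from terminal alkyne 6. α-Selective hydroalumination (i-Bu2AlH, Ni(dppp)Cl2 cat., THF) gives the internal vinylalane F1, and iodine converts it into the 2-iodo-1-alkene F2.
- t-BuLi (Et2O, −78 °C) gives the vinyllithium F3, and N-methoxy-N-methylpropanamide gives the ethyl alkenyl ketone F4.
- Trifluoroacetylation of its kinetic enolate (LiN(SiMe3)2, CF3CO2CH2CF3) gives the 1,3-diketone F5. Detrifluoroacetylative diazo transfer (MsN3, Et3N, H2O, MeCN) gives the α-diazo ketone F6.
- Irradiation of F6 with 15 in CH2Cl2 at room temperature, followed by brief heating at 80 °C, runs through 16 to 19 and comes back to the route at phenol 20.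

**Step 5.**
- What may go wrong: the ketene may add in both orientations, because the two alkyne carbons differ only in the size of their alkyl groups. ZnCl2 may also begin to strip the primary silyl ether.
- Fallback: take the orientation out of play by adding the ketene to a terminal alkyne and bringing in the methyl group afterwards by cross-coupling.
- It sets out from 6. Dichloroketene 10 (from 9 and Zn(Cu)) bonds through its carbonyl carbon to the unsubstituted alkyne carbon and gives the 4,4-dichloro-3-alkylcyclobutenone F7.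
- Zn, AcOH and TMEDA give the 3-alkylcyclobutenone F8. Br2 (CH2Cl2, −78 °C) gives the 2,3-dibromocyclobutanone F9, from which Et3N removes HBr to give the 2-bromocyclobutenone F10.
- Negishi coupling with MeZnCl (Pd(PPh3)4 cat., THF, room temperature) comes back to the route at 12.

**Step 10.**
- What may go wrong: bromination at C7 may compete, because the branched chain and the buttressing C5 methyl crowd C8a.
- Fallback: brominate both free positions and remove the unwanted halogen by selective halogen–metal exchange.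
- It sets out from 21. Excess NBS gives the 7,8a-dibromide F11.
- One equivalent of n-BuLi (THF, −78 °C) exchanges the bromine that sits between the two alkoxy groups, where the aryllithium is best stabilised, to give the 7-lithio compound F12. Methanol protonates it, which comes back to the route at 22.

Further compounds
F1 | step 8 | internal vinylalane from 6 | C=C([Al](CC(C)C)CC(C)C)[C@H](C)[C@H](O[Si](C)(C)C(C)(C)C)CO[Si](C)(C)C(C)(C)C
F2 | step 8 | 4,5-bis(tert-butyldimethylsilyloxy)-2-iodo-3-methylpent-1-ene | C=C(I)[C@H](C)[C@H](O[Si](C)(C)C(C)(C)C)CO[Si](C)(C)C(C)(C)C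
F3 | step 8 | vinyllithium from F2 | C=C([Li])[C@H](C)[C@H](O[Si](C)(C)C(C)(C)C)CO[Si](C)(C)C(C)(C)C
F4 | step 8 | ethyl alkenyl ketone | CCC(=O)C(=C)[C@H](C)[C@H](O[Si](C)(C)C(C)(C)C)CO[Si](C)(C)C(C)(C)C
F5 | step 8 | α-trifluoroacetyl ketone | CC(C(=O)C(F)(F)F)C(=O)C(=C)[C@H](C)[C@H](O[Si](C)(C)C(C)(C)C)CO[Si](C)(C)C(C)(C)C
F6 | step 8 | α-diazo ketone | CC(=[N+]=[N-])C(=O)C(=C)[C@H](C)[C@H](O[Si](C)(C)C(C)(C)C)CO[Si](C)(C)C(C)(C)C
F7 | step 5 | 4,4-dichloro-3-alkylcyclobut-2-en-1-one | O=C1C=C(C1(Cl)Cl)[C@H](C)[C@H](O[Si](C)(C)C(C)(C)C)CO[Si](C)(C)C(C)(C)C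
F8 | step 5 | 3-alkylcyclobut-2-en-1-one | O=C1C=C(C1)[C@H](C)[C@H](O[Si](C)(C)C(C)(C)C)CO[Si](C)(C)C(C)(C)C
F9 | step 5 | 2,3-dibromo-3-alkylcyclobutan-1-one | O=C1CC(Br)(C1Br)[C@H](C)[C@H](O[Si](C)(C)C(C)(C)C)CO[Si](C)(C)C(C)(C)C
F10 | step 5 | 2-bromo-3-alkylcyclobut-2-en-1-one | O=C1CC(=C1Br)[C@H](C)[C@H](O[Si](C)(C)C(C)(C)C)CO[Si](C)(C)C(C)(C)C
F11 | step 10 | 7,8a-dibromide of 21 | COc1c(Br)c(OCc2ccccc2)c(Br)c(c1C)[C@H](C)[C@H](O[Si](C)(C)C(C)(C)C)CO[Si](C)(C)C(C)(C)C
F12 | step 10 | 7-lithio-8a-bromide | COc1c([Li])c(OCc2ccccc2)c(Br)c(c1C)[C@H](C)[C@H](O[Si](C)(C)C(C)(C)C)CO[Si](C)(C)C(C)(C)C
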